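The target and the other capture product, by the list of suspects, both come from the same intermediate, so what I wanted from the four flasks was how that intermediate divides between the two nucleophiles.

| flask | substrate | first nucleophile | second nucleophile | remark | time |
|---|---|---|---|---|---|
| delta | 0.10 M | 1.2 equiv | 1.8 equiv | run made earlier |  |
| gamma | 0.10 M | 1.2 equiv | 0.90 equiv | run made earlier |  |
| beta | 0.10 M | 1.2 equiv | 1.4 equiv | run made earlier |  |
| teal | 0.10 M | 1.20 equiv (fed, over 6.0 h) | 1.80 equiv | all else is in the flask from the start; the feed brings no volume worth counting | 8.0 h |
| violet | 0.10 M | 1.20 equiv (in portions, 3, over 6.0 h) | 1.80 equiv | first portion at the start, last at 6.0 h | 8.0 h |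
| ochre | 0.10 M | 1.20 equiv | 1.80 equiv | everything together at the start | 8.0 h |
| red | 0.10 M | 1.20 equiv | 1.80 equiv (fed, over 6.0 h) | all else is in the flask from the start; the feed brings no volume worth counting | 8.0 h |

- delta (time / h: target / %, other capture product / %): 1.00: 8.1, 20.1; 2.00: 11.5, 31.3; 3.00: 12.8, 33.3; 4.00: 12.4, 36.5; 5.00: 11.7, 36.1
- gamma (time / h: target / %, other capture product / %): 0.500: 7.0, 8.8; 1.00: 11.3, 15.2; 2.00: 15.0, 17.1; 3.00: 16.4, 22.4; 6.00: 15.8, 23.1
- beta (time / h: target / %, other capture product / %): 1.33: 9.7, 21.0; 2.50: 12.5, 28.4; 4.00: 13.3, 29.3; 5.00: 13.0, 31.6; 6.00: 15.5, 31.0

(readings scatter by 1 percentage point)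

- percentages count the substrate that a species holds: one homo dimer counts as two
- the numbers in the tables scatter by 1 percentage point (one standard deviation)
- on the list of suspects stand: substrate -> intermediate; first nucleophile + intermediate -> target; second nucleophile + intermediate -> other capture product; intermediate -> solvolysis product; 2 substrate -> homo dimer; first nucleophile <-> dormant form

- the flask that comes out highest in share of target in target plus other capture product, or "all alike" when all lie within 1.5 percentage points (teal / violet / ochre / red / all alike)
- share of target in target plus other capture product at the end, teal
- share of target in target plus other capture product at the end, violet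
- share of target in target plus other capture product at the end, ochre
- share of target in target plus other capture product at the end, red

The last readings, as target over other capture product times second over first nucleophile charged, gave 0.486 in delta, 0.513 in gamma and 0.583 in beta. I took their mean, 0.527, as the capture ratio ρ, a selectivity factor counted on charged amounts. With a and b the equivalents of first and second nucleophile standing beside the intermediate:

share of target = ρa / (ρa + b)

Red has two extremes. With its whole charge of second nucleophile present from the start it is ochre, by the rule at 26.0%; with b nil, the rule gives a share of one. Where it lies between them I reckoned from the timing. The capture read in gamma at 1.00 h was 68.1% of that read at 6.00 h, so I took the earlier time as the working moment. The crossing time is the time by which red's feed has brought second nucleophile equal to ρ times the first nucleophile's charge, so that by the rule both captures run equally: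

6.0 h × ρ × 1.20 equiv / 1.80 equiv = 2.11 h

This is later than the working moment, so by the rule red is on the target's side at that moment. My reckoning, with the feeds at their working-moment amounts:

red 67.8%; teal 5.54%; violet, first portion only, 10.5%

The forecast named red highest, with teal 6.5%, violet 11%, ochre 25% and red 70%, holding that “only what is present early counts”; my teal and red lay below its figures.

The flasks gave teal 6.47%, violet 11.3%, ochre 26.0% and red 66.1%, so red came highest.

    substrate → intermediate (k = 2.30 × 10⁻⁴ s⁻¹)
    first nucleophile + intermediate → target (k = 0.0290 M⁻¹ s⁻¹)
    second nucleophile + intermediate → other capture product (k = 0.0200 M⁻¹ s⁻¹)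
    intermediate → solvolysis product (k = 0.00220 s⁻¹)
    2 substrate → homo dimer (k = 9.60 × 10⁻⁴ M⁻¹ s⁻¹)
    first nucleophile ⇌ dormant form (K = 2.30, k = 0.00190 s⁻¹)

In red, half of the turnover of the making of intermediate up to the asked time was done by 0.667 h, earlier than my crossing at 2.11 h, and red ended with 20.3% target beside 10.4% other capture product. A neighbour of red, fed over the same time with 7.20 equiv of second nucleophile, has its crossing at 0.527 h, earlier than that time of 0.667 h in red, and the neighbour's share of target came to 38.2%.

(The data are calculated on assumed constants; scatter was added.)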